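The ten-membered carbocycle is closed last, between C3 (the homoallylic ring CH2) and C4 (the ring sp2 carbon bearing the formyl carbon C15), by an intramolecular alkyl–alkenyl Negishi coupling. The step exploits that C4 lies in the ring-cis C4=C5 olefin: a (Z)-alkenyl iodide fixes this geometry beforehand, and the cis C1=C10 olefin plus the trans-fused lactone (O–C6–C7–C11–C12) fold the chain so that the C3 alkylzinc meets C4. One operation forms the ring without touching the C6, C7 and C8 stereocentres. The precursor is an open-chain diiodide carrying lactone, C8 ester and C14 acetate, assembled by an indium Barbier coupling that relays C6 to C7 and C8.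

Key step: step 16

Remark on numbering: germacrane numbering is used throughout (ring C1–C10; C11, C12, C13 = lactone methylene-acrylate unit; C14 on C10; C15 on C4). Both ring double bonds of the target are cis within the ring, although both are E by the sequence rules. TBS = tert-butyldimethylsilyl.

Assumption: in step 1 the ProPhenol antipode is the one that delivers the (S)-carbinol; the sense of induction is set by the ligand alone.

Step 1
Reactants: 1 (E)-but-2-enal; 2 3-(TBSO)prop-1-yne
Product: 3 (2E,4S)-7-(TBSO)hept-2-en-5-yn-4-ol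
Conditions: Me2Zn (3 equiv), ProPhenol ligand (10 mol%), Ph3P=O (20 mol%), toluene, 0 °C to rt
Reagents that add atoms: none
Why: Zinc–ProPhenol-catalysed enantioselective alkynylation of an enal, in which the dinuclear zinc alkoxide delivers the zinc acetylide of 2 to one aldehyde face and so sets C6 (4S in 3), the only stereocentre of the route fixed by a catalyst.

Step 2
Reactants: 3 (2E,4S)-7-(TBSO)hept-2-en-5-yn-4-ol
Product: 5 (2Z,4S,5E)-2-iodo-1-(TBSO)hepta-2,5-dien-4-ol, via cyclic sodium alkenylalanate 4 (not isolated)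
Conditions: NaAlH2(OCH2CH2OMe)2, THF, 0 °C; then I2, −78 °C to 0 °C
Reagents that add atoms: iodine, [I][I]
Why: Hydroxyl-directed trans-hydroalumination followed by iodinolysis: the O-bound Al–H delivers hydride to the proximal alkyne carbon C5, aluminium ends on C4 inside the five-membered ring of 4 and is replaced by iodine with retention, so that iodine stands cis to C6 (the later ring-cis C4=C5 geometry) while C6 is untouched.

Step 3
Reactants: 5 (2Z,4S,5E)-2-iodo-1-(TBSO)hepta-2,5-dien-4-ol; 6 2-(bromomethyl)prop-2-enoic acid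
Product: 8 (2Z,4S,5E)-2-iodo-1-(TBSO)hepta-2,5-dien-4-yl 2-(bromomethyl)prop-2-enoate, via 2-(bromomethyl)prop-2-enoyl chloride 7 (not isolated)
Conditions: 6, (COCl)2, DMF (cat.), CH2Cl2, 0 °C to rt; then 5, 2,6-lutidine, CH2Cl2, −40 °C to 0 °C
Reagents that add atoms: none
Why: O-acylation of the secondary alcohol with an acid chloride and a hindered pyridine base, which avoids a nucleophilic catalyst that could attack the allylic bromide by SN2' and leaves the C6–O bond and its configuration intact.

Step 4
Reactants: 8 (2Z,4S,5E)-2-iodo-1-(TBSO)hepta-2,5-dien-4-yl 2-(bromomethyl)prop-2-enoate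
Product: 9 (5S)-3-(bromomethyl)-5-[(1Z)-2-iodo-3-(TBSO)prop-1-en-1-yl]furan-2(5H)-one
Conditions: RuCl2(=CHPh)(H2IMes)(PCy3) (second-generation Grubbs catalyst, 5 mol%), 1,4-benzoquinone (10 mol%), toluene (5 mM), 80 °C
Reagents that add atoms: none
Why: Ring-closing metathesis between the propenyl group and the 1,1-disubstituted acrylate closes the five-membered butenolide (C7=C11) with loss of propene, while the trisubstituted alkenyl iodide is inert to the ruthenium carbene and the neutral medium leaves the acidic C6–H stereocentre alone.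

Step 5
Reactants: 10 4-(TBSO)but-1-yne
Product: 12 5-(TBSO)pent-2-yn-1-ol, via lithium 4-silyloxybutynide 11 (not isolated)
Conditions: n-BuLi, THF, −78 °C; then (CH2O)n, −78 °C to rt
Reagents that add atoms: paraformaldehyde (as formaldehyde), C=O
Why: Hydroxymethylation of a lithium acetylide by 1,2-addition to formaldehyde installs C14 as the propargylic alcohol that directs the next step.

Step 6
Reactants: 12 5-(TBSO)pent-2-yn-1-ol
Product: 13 (2E)-2-ethenyl-5-(TBSO)pent-2-en-1-ol
Conditions: CH2=CHMgCl (4 equiv), THF/cyclohexane, reflux; then aq. NH4Cl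
Reagents that add atoms: vinylmagnesium chloride, C=C[Mg]Cl
Why: Magnesium-mediated anti-carbomagnesiation of a 2-alkyn-1-ol, in which the alkoxide directs the vinyl group to the proximal carbon C10 and magnesium to C1 within a five-membered chelate, so that after protonation the vinyl group (C9=C8) is cis to the C2 chain, which is the ring-cis C1=C10 geometry.

Step 7
Reactants: 13 (2E)-2-ethenyl-5-(TBSO)pent-2-en-1-ol
Product: 14 (2E)-2-ethenyl-5-(TBSO)pent-2-en-1-yl acetate
Conditions: Ac2O, pyridine, DMAP (cat.), CH2Cl2, 0 °C to rt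
Reagents that add atoms: acetic anhydride, CC(=O)OC(C)=O
Why: DMAP-catalysed O-acetylation of the primary allylic alcohol installs the C14 acetate of the target.

Step 8
Reactants: 14 (2E)-2-ethenyl-5-(TBSO)pent-2-en-1-yl acetate
Product: 15 (2E)-2-ethenyl-5-hydroxypent-2-en-1-yl acetate
Conditions: HF·pyridine, pyridine, THF, 0 °C to rt
Reagents that add atoms: none
Why: Fluoride-mediated cleavage of the primary silyl ether under buffered, non-basic conditions that spare the allylic acetate and the diene.

Step 9
Reactants: 15 (2E)-2-ethenyl-5-hydroxypent-2-en-1-yl acetate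
Product: 16 (2E)-2-ethenyl-5-iodopent-2-en-1-yl acetate
Conditions: I2, PPh3, imidazole, CH2Cl2, 0 °C to rt
Reagents that add atoms: iodine, [I][I]
Why: Appel-type (Garegg–Samuelsson) iodination, an SN2 displacement of the alkoxyphosphonium ion by iodide, gives the primary C3 iodide needed for zinc insertion.

Step 10
Reactants: 16 (2E)-2-ethenyl-5-iodopent-2-en-1-yl acetate
Product: 18 (2E)-2-(2-hydroxyethyl)-5-iodopent-2-en-1-yl acetate, via B-alkyl-9-BBN adduct 17 (not isolated)
Conditions: 9-BBN, THF, 0 °C to rt; then NaBO3·4H2O, H2O, rt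
Reagents that add atoms: sodium perborate, [Na+].[Na+].O[B-]1(O)OO[B-](O)(O)OO1
Why: Hydroboration–oxidation in which the bulky 9-BBN adds only to the terminal CH2 (C8) of the monosubstituted olefin and not to the trisubstituted C1=C10 olefin, and mild perborate oxidation of 17 spares acetate and iodide.

Step 11
Reactants: 18 (2E)-2-(2-hydroxyethyl)-5-iodopent-2-en-1-yl acetate
Product: 19 (2E)-5-iodo-2-(2-oxoethyl)pent-2-en-1-yl acetate
Conditions: Dess–Martin periodinane, NaHCO3, CH2Cl2, 0 °C to rt
Reagents that add atoms: none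
Why: Dess–Martin oxidation under bicarbonate buffer should give the β,γ-unsaturated aldehyde without migration of the C1=C10 double bond into conjugation, and 19 is used at once.

Step 12
Reactants: 20 ethyl 2-(hydroxymethyl)prop-2-enoate
Product: 21 ethyl 2-[(TBSO)methyl]prop-2-enoate
Conditions: TBSCl, imidazole, CH2Cl2, 0 °C to rt
Reagents that add atoms: tert-butyldimethylsilyl chloride, CC(C)(C)[Si](C)(C)Cl
Why: Silylation of the primary alcohol protects the side-chain hydroxyl for the acylation and the ring closure.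

Step 13
Reactants: 21 ethyl 2-[(TBSO)methyl]prop-2-enoate
Product: 22 2-[(TBSO)methyl]prop-2-enoic acid
Conditions: LiOH, THF/H2O, 0 °C to rt; then aq. HCl to pH 3
Reagents that add atoms: lithium hydroxide, [Li+].[OH-]
Why: Saponification at low temperature, where hydroxide attack at the ester carbonyl is faster than conjugate addition to the α-substituted acrylate, gives the free acid.

Step 14
Reactants: 9 (5S)-3-(bromomethyl)-5-[(1Z)-2-iodo-3-(TBSO)prop-1-en-1-yl]furan-2(5H)-one; 19 (2E)-5-iodo-2-(2-oxoethyl)pent-2-en-1-yl acetate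
Product: 23 (4R,5S)-4-[(1S,3E)-3-(acetoxymethyl)-1-hydroxy-6-iodohex-3-en-1-yl]-5-[(1Z)-2-iodo-3-(TBSO)prop-1-en-1-yl]-3-methylideneoxolan-2-one
Conditions: In powder, THF/H2O (3:1), rt
Reagents that add atoms: none
Why: Indium-mediated Barbier allylation in which the allylindium from 9 reacts at its γ-carbon C7 through a chair Zimmerman–Traxler transition state: the C7–C8 bond forms on the butenolide face anti to the C6 iodoalkenyl group (trans lactone, 7R), the ring-locked allyl geometry with C9 equatorial places the C8 oxygen anti to C6 along C9–C8–C7–C11 (8S), the exo-methylene lactone emerges directly, and both iodides are inert to In.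

Step 15
Reactants: 23 (4R,5S)-4-[(1S,3E)-3-(acetoxymethyl)-1-hydroxy-6-iodohex-3-en-1-yl]-5-[(1Z)-2-iodo-3-(TBSO)prop-1-en-1-yl]-3-methylideneoxolan-2-one; 22 2-[(TBSO)methyl]prop-2-enoic acid
Product: 24 (1S,3E)-3-(acetoxymethyl)-6-iodo-1-{(2S,3R)-2-[(1Z)-2-iodo-3-(TBSO)prop-1-en-1-yl]-4-methylidene-5-oxooxolan-3-yl}hex-3-en-1-yl 2-[(TBSO)methyl]prop-2-enoate
Conditions: EDC·HCl, DMAP (cat.), CH2Cl2, 0 °C to rt
Reagents that add atoms: none
Why: Steglich esterification (carbodiimide activation with catalytic DMAP) of the C8 alcohol at low temperature should outrun base-induced translactonisation and proceeds with retention at C8.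

Step 16
Reactants: 24 (1S,3E)-3-(acetoxymethyl)-6-iodo-1-{(2S,3R)-2-[(1Z)-2-iodo-3-(TBSO)prop-1-en-1-yl]-4-methylidene-5-oxooxolan-3-yl}hex-3-en-1-yl 2-[(TBSO)methyl]prop-2-enoate
Product: 26 (1(10)E,4E,6R,7R,8S)-14-acetoxy-15-(TBSO)germacra-1(10),4,11(13)-trien-6,12-olid-8-yl 2-[(TBSO)methyl]prop-2-enoate, via alkylzinc iodide 25 (not isolated)
Conditions: Zn dust (activated with BrCH2CH2Br and Me3SiCl), THF, 35 °C; then slow addition (12 h) to Pd2(dba)3 (5 mol%), SPhos (20 mol%), THF/DMA, 40 °C, final 2 mM
Reagents that add atoms: none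
Why: Zinc inserts selectively into the primary C(sp3)–I bond of 24 (the alkenyl C(sp2)–I bond is inert to Zn at 35 °C) to give 25, zerovalent palladium then adds oxidatively to the (Z)-alkenyl iodide at C4 with retention, the C3–Zn bond transmetalates intramolecularly and reductive elimination forms the C3–C4 bond. The closest known reaction type is the alkyl–alkenyl Negishi coupling, run here intramolecularly in the manner of macrocyclic B-alkyl Suzuki–Miyaura and Nozaki–Hiyama–Kishi closures. The ten-membered carbocycle is closed by reductive elimination from an eleven-membered palladacycle (formally a 10-endo closure at the C4=C5 olefin), the lactone ring being already in place. No stereocentre is created: C6, C7 and C8 are untouched and the ring-cis C4=C5 geometry is carried over from the iodide set in step 2. The step needs ring closure to beat oligomerisation and to beat carbopalladation of the C11=C13 methylene; slow addition of 25 to the catalyst at high dilution, the folding imposed by the two cis olefins and the trans lactone, and the fast transmetalation of organozincs should secure this, while the mild organozinc leaves acetate, lactone and both acrylate units intact.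

Step 17
Reactants: 26 (1(10)E,4E,6R,7R,8S)-14-acetoxy-15-(TBSO)germacra-1(10),4,11(13)-trien-6,12-olid-8-yl 2-[(TBSO)methyl]prop-2-enoate
Product: 27 (1(10)E,4E,6R,7R,8S)-14-acetoxy-15-hydroxygermacra-1(10),4,11(13)-trien-6,12-olid-8-yl 2-(hydroxymethyl)prop-2-enoate
Conditions: HF·pyridine, pyridine, THF, 0 °C to rt
Reagents that add atoms: none
Why: Fluoride-mediated cleavage of both primary silyl ethers with buffered HF·pyridine, conditions under which acetate, esters, lactone and the Michael acceptors should persist.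

Step 18
Reactants: 27 (1(10)E,4E,6R,7R,8S)-14-acetoxy-15-hydroxygermacra-1(10),4,11(13)-trien-6,12-olid-8-yl 2-(hydroxymethyl)prop-2-enoate
Product: 28 (1(10)E,4E,6R,7R,8S)-14-acetoxy-15-oxogermacra-1(10),4,11(13)-trien-6,12-olid-8-yl 2-(hydroxymethyl)prop-2-enoate (CNP0198933.2)
Conditions: MnO2 (activated, excess), CH2Cl2, rt
Reagents that add atoms: none
Why: Chemoselective MnO2 oxidation of an allylic alcohol: the C15 carbinol on the electron-rich trisubstituted C4=C5 olefin should be oxidised to the enal, whereas the carbinol on the electron-poor acrylate reacts far more slowly, and the enal geometry (CHO trans to C6) is the stable one.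

Compound list
1 | (E)-but-2-enal (crotonaldehyde) | C/C=C/C=O | starting material
2 | 3-(TBSO)prop-1-yne | C#CCO[Si](C)(C)C(C)(C)C | starting material
3 | (2E,4S)-7-(TBSO)hept-2-en-5-yn-4-ol | C/C=C/[C@H](O)C#CCO[Si](C)(C)C(C)(C)C | intermediate
4 | cyclic sodium alkenylalanate: sodium (5S)-2,2-bis(2-methoxyethoxy)-5-[(1E)-prop-1-en-1-yl]-3-[(TBSO)methyl]-2,5-dihydro-1,2-oxaluminol-2-uide | C/C=C/[C@@H]1O[Al-](OCCOC)(OCCOC)C(CO[Si](C)(C)C(C)(C)C)=C1.[Na+] | intermediate
5 | (2Z,4S,5E)-2-iodo-1-(TBSO)hepta-2,5-dien-4-ol | C/C=C/[C@H](O)/C=C(\I)CO[Si](C)(C)C(C)(C)C | intermediate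
6 | 2-(bromomethyl)prop-2-enoic acid | C=C(CBr)C(=O)O | starting material
7 | 2-(bromomethyl)prop-2-enoyl chloride | C=C(CBr)C(Cl)=O | intermediate
8 | (2Z,4S,5E)-2-iodo-1-(TBSO)hepta-2,5-dien-4-yl 2-(bromomethyl)prop-2-enoate | C/C=C/[C@H](OC(=O)C(=C)CBr)/C=C(\I)CO[Si](C)(C)C(C)(C)C | intermediate
9 | (5S)-3-(bromomethyl)-5-[(1Z)-2-iodo-3-(TBSO)prop-1-en-1-yl]furan-2(5H)-one | BrCC1=C[C@H](OC1=O)/C=C(\I)CO[Si](C)(C)C(C)(C)C | intermediate
10 | 4-(TBSO)but-1-yne | C#CCCO[Si](C)(C)C(C)(C)C | starting material
11 | lithium 4-(TBSO)but-1-yn-1-ide | [Li]C#CCCO[Si](C)(C)C(C)(C)C | intermediate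
12 | 5-(TBSO)pent-2-yn-1-ol | OCC#CCCO[Si](C)(C)C(C)(C)C | intermediate
13 | (2E)-2-ethenyl-5-(TBSO)pent-2-en-1-ol | C=C/C(CO)=C\CCO[Si](C)(C)C(C)(C)C | intermediate
14 | (2E)-2-ethenyl-5-(TBSO)pent-2-en-1-yl acetate | C=C/C(COC(C)=O)=C\CCO[Si](C)(C)C(C)(C)C | intermediate
15 | (2E)-2-ethenyl-5-hydroxypent-2-en-1-yl acetate | C=C/C(COC(C)=O)=C\CCO | intermediate
16 | (2E)-2-ethenyl-5-iodopent-2-en-1-yl acetate | C=C/C(COC(C)=O)=C\CCI | intermediate
17 | 9-[(3E)-3-(acetoxymethyl)-6-iodohex-3-en-1-yl]-9-borabicyclo[3.3.1]nonane | C1CCC2CCCC1B2CC/C(COC(C)=O)=C\CCI | intermediate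
18 | (2E)-2-(2-hydroxyethyl)-5-iodopent-2-en-1-yl acetate | OCC/C(COC(C)=O)=C\CCI | intermediate
19 | (2E)-5-iodo-2-(2-oxoethyl)pent-2-en-1-yl acetate | O=CC/C(COC(C)=O)=C\CCI | intermediate
20 | ethyl 2-(hydroxymethyl)prop-2-enoate | C=C(CO)C(=O)OCC | starting material
21 | ethyl 2-[(TBSO)methyl]prop-2-enoate | C=C(CO[Si](C)(C)C(C)(C)C)C(=O)OCC | intermediate
22 | 2-[(TBSO)methyl]prop-2-enoic acid | C=C(CO[Si](C)(C)C(C)(C)C)C(=O)O | intermediate
23 | (4R,5S)-4-[(1S,3E)-3-(acetoxymethyl)-1-hydroxy-6-iodohex-3-en-1-yl]-5-[(1Z)-2-iodo-3-(TBSO)prop-1-en-1-yl]-3-methylideneoxolan-2-one | O[C@@H](C/C(COC(C)=O)=C\CCI)[C@H]1C(=C)C(=O)O[C@@H]1/C=C(\I)CO[Si](C)(C)C(C)(C)C | intermediate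
24 | (1S,3E)-3-(acetoxymethyl)-6-iodo-1-{(2S,3R)-2-[(1Z)-2-iodo-3-(TBSO)prop-1-en-1-yl]-4-methylidene-5-oxooxolan-3-yl}hex-3-en-1-yl 2-[(TBSO)methyl]prop-2-enoate | C=C(CO[Si](C)(C)C(C)(C)C)C(=O)O[C@@H](C/C(COC(C)=O)=C\CCI)[C@H]1C(=C)C(=O)O[C@@H]1/C=C(\I)CO[Si](C)(C)C(C)(C)C | intermediate
25 | alkylzinc iodide of 24 (iodozincio group in place of the primary iodide at C3) | C=C(CO[Si](C)(C)C(C)(C)C)C(=O)O[C@@H](C/C(COC(C)=O)=C\CC[Zn]I)[C@H]1C(=C)C(=O)O[C@@H]1/C=C(\I)CO[Si](C)(C)C(C)(C)C | intermediate
26 | (1(10)E,4E,6R,7R,8S)-14-acetoxy-15-(TBSO)germacra-1(10),4,11(13)-trien-6,12-olid-8-yl 2-[(TBSO)methyl]prop-2-enoate | C=C(CO[Si](C)(C)C(C)(C)C)C(=O)O[C@H]1C/C(COC(C)=O)=C\CC/C(CO[Si](C)(C)C(C)(C)C)=C\[C@H]2OC(=O)C(=C)[C@H]12 | intermediate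
27 | (1(10)E,4E,6R,7R,8S)-14-acetoxy-15-hydroxygermacra-1(10),4,11(13)-trien-6,12-olid-8-yl 2-(hydroxymethyl)prop-2-enoate | C=C(CO)C(=O)O[C@H]1C/C(COC(C)=O)=C\CC/C(CO)=C\[C@H]2OC(=O)C(=C)[C@H]12 | intermediate
28 | (1(10)E,4E,6R,7R,8S)-14-acetoxy-15-oxogermacra-1(10),4,11(13)-trien-6,12-olid-8-yl 2-(hydroxymethyl)prop-2-enoate (CNP0198933.2) | C=C(CO)C(=O)O[C@H]1C/C(COC(C)=O)=C\CC/C(C=O)=C\[C@H]2OC(=O)C(=C)[C@H]12 | target

Total step count: 18. Longest linear sequence: 12 (steps 5 to 11, then 14 to 18).

Steps most likely to fail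

Ring closure (step 16). The alkylzinc 25 may couple between molecules to give oligomers instead of the ring, the C3–Zn bond may be protonated, or the C11=C13 methylene may insert into the alkenyl–palladium bond before transmetalation. Fallback: starting from 24, a nickel-catalysed reductive cross-electrophile cyclisation (NiBr2(dme), 4,4'-di-tert-butyl-2,2'-bipyridine, Mn powder, NaI, DMA, rt, syringe-pump addition) would join C3 and C4 without a preformed organometallic, the C3 radical formed by iodine abstraction being captured at the alkenylnickel centre. The product would be 26, where the route is rejoined; this fallback makes no new compound (F0).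

Barbier coupling (step 14). The chair transition state may lose out to open or boat pathways, so that the aldehyde is attacked on the wrong face and the C8 carbinol forms with the wrong configuration; the β,γ-double bond of 19 may also migrate before addition. Fallback: starting from 9 and 19, the coupling would be run as before, and the C8 epimer of 23 F1 would be separated and esterified with acid 22 under Mitsunobu conditions (PPh3, DIAD, toluene, 0 °C). This inverts C8 and should give 24 directly, so that both epimers converge on 24.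

Alkynylation (step 1). Facial discrimination of the small enal by the zinc catalyst may be insufficient, or crotonaldehyde may oligomerise under the basic zinc conditions. Fallback: starting from 2, the lithium acetylide of 2 F2 (n-BuLi, THF, −78 °C) would be added to 1 to give racemic 3 F3. Lipase-catalysed acylation (lipase from Burkholderia cepacia, vinyl acetate, hexane, rt) should then convert the (R)-enantiomer, with the alkynyl chain as the large group, into the (R)-acetate F4 and leave the (S)-alcohol, which is separated and re-enters the route as 3.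

Further compounds
F0 | step 16 | none | none
F1 | step 14 | (4R,5S)-4-[(1R,3E)-3-(acetoxymethyl)-1-hydroxy-6-iodohex-3-en-1-yl]-5-[(1Z)-2-iodo-3-(TBSO)prop-1-en-1-yl]-3-methylideneoxolan-2-one (C8 epimer of 23) | O[C@H](C/C(COC(C)=O)=C\CCI)[C@H]1C(=C)C(=O)O[C@@H]1/C=C(\I)CO[Si](C)(C)C(C)(C)C
F2 | step 1 | lithium 3-(TBSO)prop-1-yn-1-ide (lithium acetylide of 2) | [Li]C#CCO[Si](C)(C)C(C)(C)C
F3 | step 1 | racemic (2E)-7-(TBSO)hept-2-en-5-yn-4-ol (racemic 3) | C/C=C/C(O)C#CCO[Si](C)(C)C(C)(C)C
F4 | step 1 | (2E,4R)-7-(TBSO)hept-2-en-5-yn-4-yl acetate | C/C=C/[C@@H](OC(C)=O)C#CCO[Si](C)(C)C(C)(C)C
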